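Turn the question round: what would the runs have to show for target to stand above isomer of the product A in the flask at 30 h?

| flask | starting material | remark | time |
|---|---|---|---|
| west | 0.28 M | run made earlier |  |
| east | 0.44 M | run made earlier |  |
| flask | 0.20 M |  | 30 h |

| run | time / h | isomer of the product A / % | target / % | starting material / % |
|---|---|---|---|---|
| west | 3.00 | 48.1 | 13.8 | 12.8 |
| west | 5.00 | 44.1 | 13.2 | 12.4 |
| west | 8.00 | 41.6 | 12.3 | 11.7 |
| west | 12.0 | 40.7 | 12.4 | 11.1 |
| west | 20.0 | 39.8 | 12.9 | 11.3 |
| west | 40.0 | 40.2 | 13.0 | 10.1 |
| east | 2.50 | 49.4 | 13.3 | 12.8 |
| east | 8.00 | 41.9 | 12.4 | 11.2 |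
| east | 12.0 | 40.5 | 12.7 | 11.0 |
| east | 20.0 | 41.4 | 12.7 | 11.8 |
| east | 30.0 | 41.3 | 13.3 | 10.5 |
| east | 40.0 | 40.8 | 13.5 | 11.2 |

(standard deviation of a reading: 0.5 percentage points)

- ratio of isomer of the product A to target at 15 s
- ratio of isomer of the product A to target at 30 h
- which of isomer of the product A and target there is more of at 30 h

- what may be going on: isomer of the product A <-> starting material; target <-> isomer of the product A; target <-> isomer of the product B; starting material <-> target

[isomer of the product A]/[target] would have to be below 1. From 20.0 h on, the west and east readings of isomer of the product A, summed and divided by those of target, give 3.11, the plateau ratio, our reading of the equilibrium ratio (thermodynamic control). To bring it to 1, 14 percentage points would have to pass from isomer of the product A to target, against a reading error of 0.5 points. West and east differ in charge, yet their last readings give 3.09 and 3.02, so we carry 3.11 to the flask at 30 h.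

At the other end the earliest reading, east at 2.50 h, gives 3.71, while the balance there is short by 24.5 %. We tie that excess to isomer of the product B being made. At 15 s, far earlier than that reading, we drop the excess and hold 3.11 there too, with a wide margin.

The forecast gave 4 at 15 s, 3.1 at 30 h and isomer of the product A ahead, calling the early figure “a weak extrapolation with a wide range”.

The flask gives 3.06 at 15 s and 3.10 at 30 h, with isomer of the product A ahead, 40.6 % against 13.1 %.

    isomer of the product A ⇌ starting material (k = 3.20 /h)
    target ⇌ isomer of the product A (K = 3.10, k = 0.00660 /h)
    target ⇌ isomer of the product B (K = 2.70, k = 0.900 /h)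
    starting material ⇌ target (K = 1.20, k = 3.90 /h)

In the flask, the passing of starting material into target had 99.9 % of its turnover behind it by 15.0 h, while isomer of the product A fell from 48.1 % at 3.00 h to 40.7 % at 15.0 h and target passed into isomer of the product B, a net 35.4 % of the charge up to 30 h. The plateau ratio read off the west and east runs, 3.11, stands beside 3.10 in the flask and beside 3.10 in a neighbouring flask charged with 0.050 M of starting material, which ends with 40.6 % of isomer of the product A and 13.1 % of target.

(The runs were generated by integration from invented constants; noise was put on by code.)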